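**Retrosynthetic overview**

- The target is opened at the C3=C3a quinone methide to the racemic 3-aryl-3-hydroxybenzofuran-2(3H)-one 17; debenzylation and loss of water (C3–OH with O6–H) return it.
- Feature on which the plan rests: C3 of lactone ring B carries an aryl group, the lactone carbonyl C2 and ring A carbon C3a, which is the substitution of a benzilic acid. C3 is also para-related through C3a to O6, so the hydroxyl left by a benzilic shift gives the quinone methide by dehydration alone.
- 17 is disconnected at the C3–aryl bond and at O1–C2 to the ortho-hydroxybenzil 14. Ring B is the only ring made in the route and is closed in the rearrangement step.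
- 14 comes from deoxybenzoin 12 by Riley oxidation, and 12 from Friedel–Crafts acylation at C3a of hydroquinone 8 followed by methylation of the non-chelated O5.
- Ring A comes intact from 2,5-diphenyl-1,4-benzoquinone: Thiele–Winter oxygenation at C6, O6-benzylation of the hydroxyquinone, reduction.

Key step: step 8

Remark: ring A atoms carry the benzofuranone numbering of the target (O1, C2, C3, C3a, C4–C7, C7a) throughout, also in open-chain compounds. Compounds 15–18 are racemic, and their single stereocentre disappears in step 9.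

**Route**

Step 1
Reactants: 1 2,5-diphenyl-1,4-benzoquinone; 2 acetic anhydride
Product: 3 3,6-diphenylbenzene-1,2,4-triyl triacetate
Conditions: Ac2O, cat. 70% HClO4, rt to 40 °C
Reagents that add atoms: acetic anhydride, CC(=O)OC(C)=O
Why: Thiele–Winter acetoxylation, in which the acid-activated quinone takes acetate by conjugate addition at one of the two symmetry-equivalent unsubstituted ring carbons and the hydroquinone so formed is acetylated in the same flask; the strong acid catalyst is chosen because 2,5-disubstituted quinones react slowly.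

Step 2
Reactants: 3 3,6-diphenylbenzene-1,2,4-triyl triacetate
Product: 5 2-hydroxy-3,6-diphenyl-1,4-benzoquinone, via 3,6-diphenylbenzene-1,2,4-triol 4 (not isolated)
Conditions: cat. conc. HCl, MeOH, reflux, Ar; then FeCl3·6H2O, MeOH–H2O, rt
Reagents that add atoms: none
Why: Acid-catalysed methanolysis of the three aryl acetates followed by FeCl3 oxidation of the hydroxyhydroquinone should give the hydroxy-para-quinone, the stable tautomer of this vinylogous acid.

Step 3
Reactants: 5 2-hydroxy-3,6-diphenyl-1,4-benzoquinone; 6 benzyl bromide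
Product: 7 2-(benzyloxy)-3,6-diphenyl-1,4-benzoquinone
Conditions: BnBr, K2CO3, DMF, rt to 50 °C
Reagents that add atoms: benzyl bromide, BrCc1ccccc1
Why: Williamson-type O-alkylation of the hydroxyquinone anion, which marks O6 unambiguously; C-alkylation is disfavoured because the neighbouring carbon already bears phenyl.

Step 4
Reactants: 7 2-(benzyloxy)-3,6-diphenyl-1,4-benzoquinone
Product: 8 2-(benzyloxy)-3,6-diphenylbenzene-1,4-diol
Conditions: Na2S2O4, EtOAc–H2O, rt, Ar; used at once
Reagents that add atoms: none
Why: Dithionite reduction of a para-quinone to its hydroquinone, mild enough to leave the benzyl ether untouched.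

Step 5
Reactants: 8 2-(benzyloxy)-3,6-diphenylbenzene-1,4-diol; 9 4-(benzyloxy)phenylacetic acid
Product: 10 1-[4-(benzyloxy)-2,5-dihydroxy-3,6-diphenylphenyl]-2-[4-(benzyloxy)phenyl]ethan-1-one
Conditions: BF3·OEt2 (as solvent), 75 °C, Ar; then aq. NaOAc
Reagents that add atoms: 4-(benzyloxy)phenylacetic acid, O=C(O)Cc1ccc(OCc2ccccc2)cc1
Why: BF3-mediated Friedel–Crafts acylation of a phenol by an arylacetic acid (the standard deoxybenzoin synthesis, with Fries-type transfer from any aryl ester formed first) should enter the only free ring position, C3a, which is ortho to O7a–H and para to the O6 ether.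

Step 6
Reactants: 10 1-[4-(benzyloxy)-2,5-dihydroxy-3,6-diphenylphenyl]-2-[4-(benzyloxy)phenyl]ethan-1-one; 11 iodomethane
Product: 12 1-[4-(benzyloxy)-2-hydroxy-5-methoxy-3,6-diphenylphenyl]-2-[4-(benzyloxy)phenyl]ethan-1-one
Conditions: MeI (1.1 equiv), K2CO3, acetone, 40 °C, Ar
Reagents that add atoms: iodomethane, CI
Why: Williamson methylation should be selective for O5, because the O7a hydroxyl is held in a hydrogen-bonded chelate with the ketone, as in the selective 5-O-methylation of 2,5-dihydroxyaryl ketones.

Step 7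
Reactants: 12 1-[4-(benzyloxy)-2-hydroxy-5-methoxy-3,6-diphenylphenyl]-2-[4-(benzyloxy)phenyl]ethan-1-one; 13 selenium dioxide
Product: 14 1-[4-(benzyloxy)-2-hydroxy-5-methoxy-3,6-diphenylphenyl]-2-[4-(benzyloxy)phenyl]ethane-1,2-dione
Conditions: SeO2, 1,4-dioxane–H2O, reflux
Reagents that add atoms: selenium dioxide, O=[Se]=O
Why: Riley oxidation of the doubly activated methylene of a deoxybenzoin to the 1,2-dione, which tolerates benzyl ethers and the chelated phenol; 14 may equilibrate with its ring tautomer, which does not matter for step 8.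

Step 8
Reactants: 14 1-[4-(benzyloxy)-2-hydroxy-5-methoxy-3,6-diphenylphenyl]-2-[4-(benzyloxy)phenyl]ethane-1,2-dione
Product: 17 6-(benzyloxy)-3-[4-(benzyloxy)phenyl]-3-hydroxy-5-methoxy-4,7-diphenylbenzofuran-2(3H)-one (racemic), via cyclic hemiketal alkoxide 15 (not isolated), via ring-opened benzilic acid dipotassium salt 16 (not isolated)
Conditions: KOH (5 equiv), H2O–1,4-dioxane, 80 °C, Ar; then 2 M HCl to pH 1, 50 °C
Reagents that add atoms: none
Why: This is the benzilic acid (alpha-ketol) rearrangement of an ortho-hydroxybenzil, a known route to 3-aryl-3-hydroxybenzofuran-2(3H)-ones: the O7a phenoxide adds to the distal ketone to give hemiketal alkoxide 15, whose 4-(benzyloxy)phenyl group shifts to the adjacent ring A ketone carbon while the hemiketal carbon becomes the carbonyl C2. Ring B closes by 5-exo-trig addition of O7a to the distal C=O; the aqueous base then saponifies the lactone to salt 16, and acidification closes ring B again by 5-exo-trig lactonisation. The new C3 stereocentre forms without control as a racemate, which is of no consequence because step 9 makes C3 trigonal. The step needs the aryl shift to outrun hydroxide-induced C–C cleavage of the dione, and the ortho phenoxide should secure this by making the carbonyl addition intramolecular. Which aryl group migrates is not an issue, since migration of either one in the open dianion leads to the same acid, and argon excludes oxidative cleavage of the dione.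

Step 9
Reactants: 17 6-(benzyloxy)-3-[4-(benzyloxy)phenyl]-3-hydroxy-5-methoxy-4,7-diphenylbenzofuran-2(3H)-one
Product: 19 3-(4-hydroxyphenyl)-5-methoxy-4,7-diphenylbenzofuran-2,6-dione (CNP0282683.0), via debenzylated triol 18 (not isolated)
Conditions: BCl3 (1 M in CH2Cl2, 6 equiv), C6HMe5 (8 equiv), CH2Cl2, −78 → −20 °C; then H2O, rt
Reagents that add atoms: none
Why: BCl3 with pentamethylbenzene as benzyl cation scavenger is a known low-temperature cleavage of aryl benzyl ethers that should spare the methyl ether, and the doubly benzylic C3 hydroxyl para-related to the freed O6 should then ionise under the Lewis acid and lose water by 1,6-elimination (acid-mediated para-quinone methide formation).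

**Compound list**

1 | 2,5-diphenyl-1,4-benzoquinone | O=C1C=C(c2ccccc2)C(=O)C=C1c1ccccc1 | starting material
2 | acetic anhydride | CC(=O)OC(C)=O | starting material
3 | 3,6-diphenylbenzene-1,2,4-triyl triacetate | CC(=O)Oc1cc(-c2ccccc2)c(OC(C)=O)c(OC(C)=O)c1-c1ccccc1 | intermediate
4 | 3,6-diphenylbenzene-1,2,4-triol (not isolated) | Oc1cc(-c2ccccc2)c(O)c(O)c1-c1ccccc1 | intermediate
5 | 2-hydroxy-3,6-diphenyl-1,4-benzoquinone | O=C1C=C(c2ccccc2)C(=O)C(O)=C1c1ccccc1 | intermediate
6 | benzyl bromide | BrCc1ccccc1 | starting material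
7 | 2-(benzyloxy)-3,6-diphenyl-1,4-benzoquinone | O=C1C=C(c2ccccc2)C(=O)C(OCc2ccccc2)=C1c1ccccc1 | intermediate
8 | 2-(benzyloxy)-3,6-diphenylbenzene-1,4-diol | Oc1cc(-c2ccccc2)c(O)c(OCc2ccccc2)c1-c1ccccc1 | intermediate
9 | 4-(benzyloxy)phenylacetic acid | O=C(O)Cc1ccc(OCc2ccccc2)cc1 | starting material
10 | 1-[4-(benzyloxy)-2,5-dihydroxy-3,6-diphenylphenyl]-2-[4-(benzyloxy)phenyl]ethan-1-one | Oc1c(OCc2ccccc2)c(-c2ccccc2)c(O)c(C(=O)Cc2ccc(OCc3ccccc3)cc2)c1-c1ccccc1 | intermediate
11 | iodomethane | CI | starting material
12 | 1-[4-(benzyloxy)-2-hydroxy-5-methoxy-3,6-diphenylphenyl]-2-[4-(benzyloxy)phenyl]ethan-1-one | COc1c(OCc2ccccc2)c(-c2ccccc2)c(O)c(C(=O)Cc2ccc(OCc3ccccc3)cc2)c1-c1ccccc1 | intermediate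
13 | selenium dioxide | O=[Se]=O | starting material
14 | 1-[4-(benzyloxy)-2-hydroxy-5-methoxy-3,6-diphenylphenyl]-2-[4-(benzyloxy)phenyl]ethane-1,2-dione | COc1c(OCc2ccccc2)c(-c2ccccc2)c(O)c(C(=O)C(=O)c2ccc(OCc3ccccc3)cc2)c1-c1ccccc1 | intermediate
15 | potassium alkoxide of racemic 6-(benzyloxy)-2-[4-(benzyloxy)phenyl]-2-hydroxy-5-methoxy-4,7-diphenylbenzofuran-3(2H)-one (cyclic hemiketal, not isolated) | COc1c(OCc2ccccc2)c(-c2ccccc2)c2OC([O-])(c3ccc(OCc4ccccc4)cc3)C(=O)c2c1-c1ccccc1.[K+] | intermediate
16 | dipotassium salt of racemic 2-[4-(benzyloxy)-2-hydroxy-5-methoxy-3,6-diphenylphenyl]-2-[4-(benzyloxy)phenyl]-2-hydroxyacetic acid (phenoxide and carboxylate, not isolated) | COc1c(OCc2ccccc2)c(-c2ccccc2)c([O-])c(C(O)(C(=O)[O-])c2ccc(OCc3ccccc3)cc2)c1-c1ccccc1.[K+].[K+] | intermediate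
17 | racemic 6-(benzyloxy)-3-[4-(benzyloxy)phenyl]-3-hydroxy-5-methoxy-4,7-diphenylbenzofuran-2(3H)-one | COc1c(OCc2ccccc2)c(-c2ccccc2)c2OC(=O)C(O)(c3ccc(OCc4ccccc4)cc3)c2c1-c1ccccc1 | intermediate
18 | racemic 3,6-dihydroxy-3-(4-hydroxyphenyl)-5-methoxy-4,7-diphenylbenzofuran-2(3H)-one (held as boron esters until the quench, drawn as the free triol, not isolated) | COc1c(O)c(-c2ccccc2)c2OC(=O)C(O)(c3ccc(O)cc3)c2c1-c1ccccc1 | intermediate
19 | 3-(4-hydroxyphenyl)-5-methoxy-4,7-diphenylbenzofuran-2,6-dione (CNP0282683.0) | COC1=C(c2ccccc2)C2=C(c3ccc(O)cc3)C(=O)OC2=C(c2ccccc2)C1=O | target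

**Step count and risks**

Total step count: 9. Longest linear sequence: 9 steps (from 1 to 19; compound 9 enters as a purchased side component).

Steps most likely to fail:

Step 5. The benzyl ethers may be lost or may migrate in hot BF3·OEt2, and the acylating species may fail to enter the position flanked by phenyl and hydroxyl. The fallback builds the same ketone through a small electrophile and a carbanion and sets out from 8. Magnesium-phenoxide-directed ortho-formylation (MgCl2, Et3N, paraformaldehyde, MeCN, reflux) should give 4-(benzyloxy)-2,5-dihydroxy-3,6-diphenylbenzaldehyde F1. Methylation of the non-chelated O5 (MeI, K2CO3, acetone) should give 4-(benzyloxy)-2-hydroxy-5-methoxy-3,6-diphenylbenzaldehyde F2. Addition of 4-(benzyloxy)benzylmagnesium chloride (2.5 equiv, THF, 0 °C) should give racemic 3-(benzyloxy)-6-{2-[4-(benzyloxy)phenyl]-1-hydroxyethyl}-4-methoxy-2,5-diphenylphenol F3. Oxidation of the benzylic alcohol with MnO2 in CH2Cl2 comes back to the route at 12.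

Step 8. Hydroxide may attack the dione and cleave the central C–C bond faster than the aryl group shifts, and the crowded C3 may slow the migration. The fallback forms the C3–aryl bond by carbonyl addition instead of rearrangement and sets out from 8. Oxalyl chloride (CH2Cl2, 0 °C to reflux, then aqueous work-up) should acylate O7a and close onto C3a to give 6-(benzyloxy)-5-hydroxy-4,7-diphenylbenzofuran-2,3-dione F4. 4-(Benzyloxy)phenylmagnesium bromide (2.2 equiv, THF, −78 °C) should add to the ketone carbonyl C3 to give racemic 6-(benzyloxy)-3-[4-(benzyloxy)phenyl]-3,5-dihydroxy-4,7-diphenylbenzofuran-2(3H)-one F5. Methylation of the phenolic O5 (MeI, K2CO3, acetone) comes back to the route at 17.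

Step 9. The Lewis acid may also cleave the methyl ether once the neighbouring O6 is freed and can chelate boron, the benzyl cation may re-alkylate the electron-rich rings, or the tertiary alcohol may ionise incompletely. The fallback separates deprotection from formation of the chromophore and sets out from 17. Hydrogenolysis (H2, Pd/C, EtOAc–AcOH) should remove both benzyl ethers and the benzylic C3–O bond, directly or through reduction of the quinone methide formed on the catalyst. This should give racemic 6-hydroxy-3-(4-hydroxyphenyl)-5-methoxy-4,7-diphenylbenzofuran-2(3H)-one F6. Dehydrogenation of this para-hydroxybenzylic C–H with DDQ (1.05 equiv, 1,4-dioxane, rt) comes back to the route at 19.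

**Further compounds**

F1 | step 5 | 4-(benzyloxy)-2,5-dihydroxy-3,6-diphenylbenzaldehyde | O=Cc1c(O)c(-c2ccccc2)c(OCc2ccccc2)c(O)c1-c1ccccc1
F2 | step 5 | 4-(benzyloxy)-2-hydroxy-5-methoxy-3,6-diphenylbenzaldehyde | COc1c(OCc2ccccc2)c(-c2ccccc2)c(O)c(C=O)c1-c1ccccc1
F3 | step 5 | racemic 3-(benzyloxy)-6-{2-[4-(benzyloxy)phenyl]-1-hydroxyethyl}-4-methoxy-2,5-diphenylphenol | COc1c(OCc2ccccc2)c(-c2ccccc2)c(O)c(C(O)Cc2ccc(OCc3ccccc3)cc2)c1-c1ccccc1
F4 | step 8 | 6-(benzyloxy)-5-hydroxy-4,7-diphenylbenzofuran-2,3-dione | O=C1Oc2c(-c3ccccc3)c(OCc3ccccc3)c(O)c(-c3ccccc3)c2C1=O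
F5 | step 8 | racemic 6-(benzyloxy)-3-[4-(benzyloxy)phenyl]-3,5-dihydroxy-4,7-diphenylbenzofuran-2(3H)-one | Oc1c(OCc2ccccc2)c(-c2ccccc2)c2OC(=O)C(O)(c3ccc(OCc4ccccc4)cc3)c2c1-c1ccccc1
F6 | step 9 | racemic 6-hydroxy-3-(4-hydroxyphenyl)-5-methoxy-4,7-diphenylbenzofuran-2(3H)-one | COc1c(O)c(-c2ccccc2)c2OC(=O)C(c3ccc(O)cc3)c2c1-c1ccccc1
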